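The ketone carbon C9 and the acetoxy carbon C14 are 1,5-related twice, via C10–C11–C12 and via C8–C13–C12. With C14 as a ketone, the C12–C13 bridge of the bicyclo[2.2.2]octane is therefore a tigloyl dienophile added across a 2-silyloxycyclohexadiene. Cutting C11–C12 and C8–C13 removes ring C and ring B together. This leaves a monocyclic 4,4-disubstituted cyclohexenone whose C6 carries the linalool-type chain and a tigloyl-terminated tether. One intramolecular Diels–Alder reaction closes ring C (C6, C11, C12, C14, C15, C16) and the bicycle and sets C8, C11, C12 and C13. C6/C16 come from a δ-lactone template, C3 from (S)-linalool.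

Key step: step 12

Numbering: skeletal atoms follow the target SMILES, methyl branches left out. C1=C2 vinyl, C3 carbinol, C4, C5 chain, C6 quaternary ring carbon, C7 CH2, C8 bridgehead next to C=O, C9 C=O, C10 CH2, C11 bridgehead, C12 quaternary C–CH3, C13 CH–CH3, C14 CH–OAc, C15 CH2, C16 CH–CH3. Ring A = C6–C7–C8–C9–C10–C11, ring B = C8–C9–C10–C11–C12–C13, ring C = C6–C11–C12–C14–C15–C16. In this numbering the target is 3S,6S,8R,11S,12S,13R,14R,16R.

Assumption: (S)-(+)-linalool (coriandrol) of high enantiomeric purity is taken as a commercial material. Its stereocentre has the same spatial arrangement as C3 of the target.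

Step 1
Reactants: 1 (S)-(+)-linalool
Product: 2 (S)-linalool tert-butyldimethylsilyl ether
Conditions: TBSOTf, 2,6-lutidine, CH2Cl2, 0 °C to rt
Reagents that add atoms: tert-butyldimethylsilyl triflate CC(C)(C)[Si](C)(C)OS(=O)(=O)C(F)(F)F
Why: Silyl triflate silylation of a hindered tertiary alcohol, in which the C3 stereocentre (S, chiral pool) is not touched and is carried unchanged to the target.

Step 2
Reactants: 2 (S)-linalool tert-butyldimethylsilyl ether
Product: 4 (4S)-4-(tert-butyldimethylsilyloxy)-4-methylhex-5-enoic acid, via aldehyde 3 (not isolated)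
Conditions: O3 (1.0 equiv), acetone/H2O, 0 °C; then NaClO2, NaH2PO4, 0 °C to rt
Reagents that add atoms: ozone [O-][O+]=O; water O; sodium chlorite [Na+].[O-]Cl=O
Why: Chemoselective ozonolysis of the electron-rich trisubstituted alkene beside the hindered, inductively deactivated vinyl group, run in wet acetone so that aldehyde 3 forms directly, followed in the same flask by Pinnick oxidation with the released H2O2 acting as hypochlorite scavenger.

Step 3
Reactants: 4 (4S)-4-(tert-butyldimethylsilyloxy)-4-methylhex-5-enoic acid
Product: 6 (3S)-3-(tert-butyldimethylsilyloxy)-5-iodo-3-methylpent-1-ene, via thiohydroxamate ester 5 (not isolated)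
Conditions: 1-hydroxypyridine-2(1H)-thione, DCC, CH2Cl2, 0 °C, dark; then CHI3, hν (tungsten lamp), reflux
Reagents that add atoms: iodoform IC(I)I; 1-hydroxypyridine-2(1H)-thione ON1C=CC=CC1=S (atoms of intermediate 5 only)
Why: Barton decarboxylative iodination, in which ester 5 fragments in a radical chain to the primary C5 radical that abstracts iodine from CHI3 faster than it can attack the vinyl group (only a four-membered closure would be open), so the one surplus carbon of linalool is excised.

Step 4
Reactants: 7 methyl hydrogen (R)-3-methylglutarate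
Product: 9 (4R)-4-methyltetrahydro-2H-pyran-2-one, via hydroxy ester 8 (not isolated)
Conditions: BH3·SMe2, THF, −10 °C to rt; H2O; then TsOH·H2O (cat.), toluene, rt
Reagents that add atoms: none
Why: Chemoselective borane reduction of the free acid beside the methyl ester followed by acid-catalysed lactonisation, so that C16 (R) is taken from the commercial half-ester and reduction of the acid arm gives the R lactone.

Step 5
Reactants: 9 (4R)-4-methyltetrahydro-2H-pyran-2-one; 6 (3S)-3-(tert-butyldimethylsilyloxy)-5-iodo-3-methylpent-1-ene
Product: 10 (3S,4R)-3-[(3S)-3-(tert-butyldimethylsilyloxy)-3-methylpent-4-en-1-yl]-4-methyltetrahydro-2H-pyran-2-one (3,4-trans)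
Conditions: LiN(iPr)2, THF, −78 °C; then 6, DMPU, −78 to −20 °C
Reagents that add atoms: none
Why: SN2 alkylation of the lithium lactone enolate by a primary iodide, which enters anti to the C16 methyl group to give the trans lactone (this C6 centre is made planar again in step 6).

Step 6
Reactants: 10 trans-alkylated lactone; 11 2-(2-iodoethyl)-2-methyl-1,3-dioxolane
Product: 12 (3S,4R)-3-[(3S)-3-(tert-butyldimethylsilyloxy)-3-methylpent-4-en-1-yl]-4-methyl-3-[2-(2-methyl-1,3-dioxolan-2-yl)ethyl]tetrahydro-2H-pyran-2-one
Conditions: LiN(iPr)2, THF, −78 to 0 °C; then 11, DMPU, −40 °C to rt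
Reagents that add atoms: none
Why: Second lactone enolate alkylation, in which the C16 methyl group turns pseudoaxial to escape allylic strain with the C5 chain and shields one face of the tetrasubstituted enolate, so the 3-oxobutyl equivalent (C7–C10) enters anti to it and sets quaternary C6 with C7 trans and C5 cis to that methyl group.

Step 7
Reactants: 12 quaternary lactone
Product: 13 (2S,3R)-2-[(3S)-3-(tert-butyldimethylsilyloxy)-3-methylpent-4-en-1-yl]-3-methyl-2-[2-(2-methyl-1,3-dioxolan-2-yl)ethyl]pentane-1,5-diol
Conditions: LiAlH4, Et2O, 0 °C to rt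
Reagents that add atoms: none
Why: Hydride reduction of the lactone to the 1,5-diol, with ketal, silyl ether and vinyl group inert and no stereocentre affected.

Step 8
Reactants: 13 1,5-diol
Product: 15 (4R,5S)-5-[(3S)-3-(tert-butyldimethylsilyloxy)-3-methylpent-4-en-1-yl]-4-methyl-5-[2-(2-methyl-1,3-dioxolan-2-yl)ethyl]tetrahydro-2H-pyran-2-one, via lactol 14 (not isolated)
Conditions: TEMPO (cat.), PhI(OAc)2, CH2Cl2, rt
Reagents that add atoms: none
Why: Oxoammonium-mediated oxidative lactonisation of a 1,5-diol, which attacks the unhindered C14 alcohol rather than the neopentyl C11 alcohol, closes to lactol 14 and oxidises it further, so the carbonyl group is moved from C11 to C14 and a free hydroxy enone (prone to oxa-Michael closure) is never formed.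

Step 9
Reactants: 15 transposed lactone; 16 (E)-2-bromobut-2-ene
Product: 18 (2E,6R,7S,10S)-10-(tert-butyldimethylsilyloxy)-7-(hydroxymethyl)-3,6,10-trimethyl-7-[2-(2-methyl-1,3-dioxolan-2-yl)ethyl]dodeca-2,11-dien-4-one, via alkenyllithium 17 (not isolated)
Conditions: 16, t-BuLi (2 equiv), Et2O, −78 °C; then 15, THF, −78 °C
Reagents that add atoms: tert-butyllithium [Li]C(C)(C)C (lithium of intermediate 17 only)
Why: Bromine–lithium exchange with retention of alkene geometry and single addition of the alkenyllithium to the δ-lactone, whose tetrahedral lithium hemiketal survives at −78 °C until work-up, gives the E (tigloyl) enone C14(=O)–C12(CH3)=C13H–CH3.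

Step 10
Reactants: 18 hydroxy enone
Product: 19 C11 aldehyde (compound 18 with CHO in place of CH2OH on C6)
Conditions: Dess–Martin periodinane, CH2Cl2, 0 °C to rt
Reagents that add atoms: none
Why: Dess–Martin oxidation of the neopentyl primary alcohol (drawn from its hemiketal equilibrium) to a non-enolisable aldehyde, with no epimerisable centre involved.

Step 11
Reactants: 19 C11 aldehyde
Product: 21 (4S)-4-[(3S)-3-(tert-butyldimethylsilyloxy)-3-methylpent-4-en-1-yl]-4-[(2R,5E)-5-methyl-4-oxohept-5-en-2-yl]cyclohex-2-en-1-one, via keto aldehyde 20 (not isolated)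
Conditions: PPTS, acetone/H2O, 50 °C; then piperidine, AcOH, toluene, 60 °C
Reagents that add atoms: water O
Why: Mild ketal hydrolysis followed by amine–acid-catalysed intramolecular aldol condensation (the ring-closing half of a Robinson annulation), in which only the C10 methyl group can reach the non-enolisable C11 aldehyde through a six-membered ring, other aldol adducts are reversible, and the conjugated ring A enone is the sink.

Step 12
Reactants: 21 monocyclic bis-enone
Product: 23 tricyclic Diels–Alder adduct (C9 silyl enol ether with C9=C10; C14 ketone; C12 and C13 methyl groups cis and facing the C9=C10 bridge), via silyloxydiene 22 (not isolated)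
Conditions: TBSOTf (1.05 equiv), Et3N, CH2Cl2, −78 to 0 °C; solvent exchange; toluene, BHT (cat.), 150 °C, sealed tube
Reagents that add atoms: tert-butyldimethylsilyl triflate CC(C)(C)[Si](C)(C)OS(=O)(=O)C(F)(F)F
Why: Soft enolisation of the ring enone with TBSOTf/Et3N can only remove a C8 proton (C6 is quaternary) and gives the cross-conjugated 2-silyloxy-1,3-diene 22 (C8=C9–C10=C11), which on heating adds the tigloyl C12=C13 bond in a concerted, asynchronous, normal-electron-demand intramolecular Diels–Alder reaction; the closest known reaction type is the cycloaddition of 2-silyloxycyclohexa-1,3-dienes to tethered enones, the thermal counterpart of the intramolecular double Michael reaction. Bond C11–C12 closes ring C as a six-membered ring in the fused mode of a 1,7,9-decatriene (four-atom link C6–C16–C15–C14 from diene terminus C11 to C12), while bond C8–C13 closes ring B in the bridged sense and completes the bicyclo[2.2.2]octene. C8 and C11 are controlled by C6, because the dienophile can only reach the diene face on which its tether stands; C12 is controlled by the tether, which holds C14 exo above the C6–C7 bridge and turns the C12 methyl group towards C9=C10; C13 is controlled by the E geometry of the alkene, which suprafacial addition translates into a C13 methyl group cis to the C12 methyl group. Regiochemistry is matched, since the nucleophilic diene terminus C8 meets the β-carbon C13. Two chemoselectivities are needed: silylation at C8 rather than C15, secured by the branched C16 and the α-methyl group that shield the acyclic ketone (a C15 silyl enol ether cannot cyclise and returns 21 on hydrolysis), and reaction of the enone rather than of the side-chain vinyl group, which hangs on the opposite diene face at the same distance but carries no activating group. The adduct keeps C9 masked as a silyl enol ether, so C14 is the only free ketone in step 13.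

Step 13
Reactants: 23 tricyclic adduct
Product: 24 equatorial (14R) alcohol (C14–OH trans to the C12 methyl group on ring C; C9 silyl enol ether retained)
Conditions: SmI2, H2O, THF, 0 °C to rt
Reagents that add atoms: none
Why: Single-electron (ketyl) reduction, which is little affected by the shielding of both carbonyl faces (C13–H above, axial C16 methyl group below) and should deliver the thermodynamically preferred equatorial alcohol, the axial epimer suffering a syn-axial OH/CH3 interaction.

Step 14
Reactants: 24 equatorial alcohol
Product: 25 C14 acetate (bis-silylated target)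
Conditions: Ac2O, DMAP, pyridine, rt to 40 °C
Reagents that add atoms: acetic anhydride CC(=O)OC(C)=O
Why: DMAP-catalysed acylation of the only free hydroxyl group with retention at C14, the silyl enol ether and the tertiary silyl ether being stable to these basic conditions.

Step 15
Reactants: 25 C14 acetate
Product: 26 CNP0281208.1 (target)
Conditions: HF·pyridine, pyridine, THF, 0 °C to rt
Reagents that add atoms: none
Why: Fluoride-mediated global desilylation, in which the silyl enol ether gives the C9 ketone by protonation at non-stereogenic C10 (bridgehead C8 cannot epimerise), the tertiary silyl ether gives the C3 alcohol by Si–O cleavage with retention, and the acetate is inert to buffered HF.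

Compound list
1 | (S)-(+)-linalool, (3S)-3,7-dimethylocta-1,6-dien-3-ol | C=C[C@@](C)(O)CCC=C(C)C | starting material
2 | (S)-linalool tert-butyldimethylsilyl ether | C=C[C@@](C)(O[Si](C)(C)C(C)(C)C)CCC=C(C)C | intermediate
3 | (4S)-4-(tert-butyldimethylsilyloxy)-4-methylhex-5-enal | C=C[C@@](C)(O[Si](C)(C)C(C)(C)C)CCC=O | intermediate
4 | (4S)-4-(tert-butyldimethylsilyloxy)-4-methylhex-5-enoic acid | C=C[C@@](C)(O[Si](C)(C)C(C)(C)C)CCC(=O)O | intermediate
5 | 2-thioxopyridin-1(2H)-yl ester of 4 | C=C[C@@](C)(O[Si](C)(C)C(C)(C)C)CCC(=O)ON1C=CC=CC1=S | intermediate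
6 | (3S)-3-(tert-butyldimethylsilyloxy)-5-iodo-3-methylpent-1-ene | C=C[C@@](C)(O[Si](C)(C)C(C)(C)C)CCI | intermediate
7 | methyl hydrogen (R)-3-methylglutarate, (3R)-5-methoxy-3-methyl-5-oxopentanoic acid | COC(=O)C[C@H](C)CC(=O)O | starting material
8 | methyl (3R)-5-hydroxy-3-methylpentanoate | COC(=O)C[C@H](C)CCO | intermediate
9 | (4R)-4-methyltetrahydro-2H-pyran-2-one | C[C@@H]1CCOC(=O)C1 | intermediate
10 | (3S,4R)-trans-3-alkyl-4-methyl lactone (alkyl = C1–C5 chain) | C=C[C@@](C)(O[Si](C)(C)C(C)(C)C)CC[C@@H]1C(=O)OCC[C@H]1C | intermediate
11 | 2-(2-iodoethyl)-2-methyl-1,3-dioxolane | CC1(CCI)OCCO1 | starting material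
12 | (3S,4R)-3,3-dialkyl-4-methyl lactone (C5 chain cis, C7 chain trans to the ring methyl group) | C=C[C@@](C)(O[Si](C)(C)C(C)(C)C)CC[C@@]1(CCC2(C)OCCO2)C(=O)OCC[C@H]1C | intermediate
13 | (2S,3R)-1,5-diol from 12 | C=C[C@@](C)(O[Si](C)(C)C(C)(C)C)CC[C@](CO)(CCC1(C)OCCO1)[C@H](C)CCO | intermediate
14 | C14 lactol (mixture of anomers) | C=C[C@@](C)(O[Si](C)(C)C(C)(C)C)CC[C@@]1(CCC2(C)OCCO2)COC(O)C[C@H]1C | intermediate
15 | (4R,5S)-transposed lactone (carbonyl at C14) | C=C[C@@](C)(O[Si](C)(C)C(C)(C)C)CC[C@@]1(CCC2(C)OCCO2)COC(=O)C[C@H]1C | intermediate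
16 | (E)-2-bromobut-2-ene (the two methyl groups cis) | C/C=C(\C)Br | starting material
17 | but-2-en-2-yllithium, Li in the place of Br of 16, the two methyl groups cis | C/C=C(\C)[Li] | intermediate
18 | hydroxy enone (2E,6R,7S,10S) | C=C[C@@](C)(O[Si](C)(C)C(C)(C)C)CC[C@](CO)(CCC1(C)OCCO1)[C@H](C)CC(=O)/C(C)=C/C | intermediate
19 | C11 aldehyde with tigloyl ketone and C9 ketal | C=C[C@@](C)(O[Si](C)(C)C(C)(C)C)CC[C@](C=O)(CCC1(C)OCCO1)[C@H](C)CC(=O)/C(C)=C/C | intermediate
20 | keto aldehyde (free C9 methyl ketone) | C=C[C@@](C)(O[Si](C)(C)C(C)(C)C)CC[C@](C=O)(CCC(C)=O)[C@H](C)CC(=O)/C(C)=C/C | intermediate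
21 | (4S)-4,4-disubstituted cyclohex-2-enone with (3S) side chain and (2R,5E) tigloyl tether | C=C[C@@](C)(O[Si](C)(C)C(C)(C)C)CC[C@@]1(C=CC(=O)CC1)[C@H](C)CC(=O)/C(C)=C/C | intermediate
22 | 2-(tert-butyldimethylsilyloxy)cyclohexa-1,3-diene derived from 21 | C=C[C@@](C)(O[Si](C)(C)C(C)(C)C)CC[C@@]1(C=CC(O[Si](C)(C)C(C)(C)C)=CC1)[C@H](C)CC(=O)/C(C)=C/C | intermediate
23 | tricyclic adduct, C9 silyl enol ether, C14 ketone; C3, C6, C8, C11, C12, C13, C16 as in the target | C=C[C@@](C)(O[Si](C)(C)C(C)(C)C)CC[C@@]12C[C@H]3C(O[Si](C)(C)C(C)(C)C)=C[C@@H]1[C@](C)([C@@H]3C)C(=O)C[C@H]2C | intermediate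
24 | equatorial C14 alcohol | C=C[C@@](C)(O[Si](C)(C)C(C)(C)C)CC[C@@]12C[C@H]3C(O[Si](C)(C)C(C)(C)C)=C[C@@H]1[C@](C)([C@@H]3C)[C@H](O)C[C@H]2C | intermediate
25 | C14 acetate, bis-silylated target | C=C[C@@](C)(O[Si](C)(C)C(C)(C)C)CC[C@@]12C[C@H]3C(O[Si](C)(C)C(C)(C)C)=C[C@@H]1[C@](C)([C@@H]3C)[C@H](OC(C)=O)C[C@H]2C | intermediate
26 | CNP0281208.1 | C=C[C@@](C)(O)CC[C@@]12C[C@H]3C(=O)C[C@@H]1[C@](C)([C@@H]3C)[C@H](OC(C)=O)C[C@H]2C | target

Total step count: 15. Longest linear sequence: 14 (steps 1–3 and 5–15, from (S)-linalool).

Steps most likely to fail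

Step 12. The enol silylation may not discriminate cleanly between C8 and C15. The cycloaddition of the trisubstituted dienophile onto the hindered terminus C11 may also be so slow that loss of the silyl enol ether, or cycloaddition of the side-chain vinyl group, competes. The fallback replaces the pericyclic closure by an anionic one. It sets out from 21, which is treated with LiN(SiMe3)2 in THF/hexane (−78 °C to rt). Under proton-transfer equilibration the C8 dienolate is drained through an intramolecular double Michael reaction (C8 to C13, then C12 to C11) to the tricyclic 9,14-diketone F1. The less hindered C9 ketone, which can enolise only towards C10 because C8 is a bridgehead, is then silylated selectively (TBSOTf, Et3N, CH2Cl2, −78 °C). The route is rejoined at 23.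

Step 13. Protonation of the reduced ketyl may show poor stereocontrol. The Lewis acidic samarium salts may also hydrolyse the silyl enol ether, which would expose C9 to reduction. The fallback separates reduction from stereocontrol. From 23, LiAlH4 (Et2O, 0 °C) should attack from the face guarded only by C13–H and give mainly the axial C14 epimeric alcohol F2. This epimer is then equilibrated under Meerwein–Ponndorf–Verley/Oppenauer conditions (Al(OiPr)3, a trace of acetone, toluene, heat) to the more stable equatorial alcohol. The route is rejoined at 24.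

Step 6. Substitution at the tetrasubstituted enolate may be slow, so that elimination of HI from 11 and proton transfer take over. The fallback forms the quaternary centre by conjugate addition instead of substitution. From 10, LiN(iPr)2/TMSCl (THF, −78 °C) gives the trimethylsilyl ketene acetal F3. A Mukaiyama–Michael addition to methyl vinyl ketone (Sc(OTf)3 cat., CH2Cl2, −78 °C), again anti to the C16 methyl group, gives the 3-oxobutyl lactone F4. Ketalisation (ethylene glycol, PPTS, benzene, water separator) rejoins the route at 12.

Further compounds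
F1 | step 12 | tricyclic 9,14-diketone | C=C[C@@](C)(O[Si](C)(C)C(C)(C)C)CC[C@@]12C[C@H]3C(=O)C[C@@H]1[C@](C)([C@@H]3C)C(=O)C[C@H]2C
F2 | step 13 | axial C14 epimeric alcohol | C=C[C@@](C)(O[Si](C)(C)C(C)(C)C)CC[C@@]12C[C@H]3C(O[Si](C)(C)C(C)(C)C)=C[C@@H]1[C@](C)([C@@H]3C)[C@@H](O)C[C@H]2C
F3 | step 6 | trimethylsilyl ketene acetal of 10 | C=C[C@@](C)(O[Si](C)(C)C(C)(C)C)CCC1=C(O[Si](C)(C)C)OCC[C@H]1C
F4 | step 6 | 3-oxobutyl lactone | C=C[C@@](C)(O[Si](C)(C)C(C)(C)C)CC[C@@]1(CCC(C)=O)C(=O)OCC[C@H]1C
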